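Retrosynthesis (labdane numbering, used throughout): both acetates and the C2–H bond go back to a C2 ketone, C13=C14 to the olefination of a C13 methyl ketone, and C8–C17 to the C7=C8 enol triflate of a C8 ketone.
Ring B of this trans-decalone is then contracted. Removing H from C5 and drawing a C5–C7 bond gives a bicyclo[3.1.0]hexan-2-one (five-membered ring C5–C7–C8–C9–C10, cyclopropane C5–C6–C7) fused to ring A.
The enabling feature is that C8 (later sp2) is the neighbour of C7, while C5 is a tertiary centre between quaternary C4 and C10. A ketyl at C8 can therefore break C5–C7 and leave a tertiary radical inside a six-membered ring.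
Further cuts: C6 (CH2 transfer to C5=C7), C9–C11 (Michael addition to methyl vinyl ketone), C5=C7 (aldol condensation), the C8 oxygen (Wacker oxidation) and C9–C10 (allylation of the ring A ketone).
Forward order: ring A is bought as 2,2,6-trimethylcyclohexane-1,4-dione; then come the cyclopentenone, the side-chain ketone, the cyclopropane, enlargement to ring B, the C17 methyl and the completed chain.
Stereochemistry: C10 comes from the Pd/(S)-t-BuPHOX allylation, C5 and C9 are set in the key step under control of C10, C2 by hydride attack opposite the axial C4 and C10 methyls, and 13E by the Horner–Wadsworth–Emmons reaction.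

Key step: step 11

Remark: racemic 1 is taken as a commercial compound; its only stereocentre is erased in step 2.

Step 1
Reactants: 1 2,2,6-trimethylcyclohexane-1,4-dione (racemic)
Product: 2 7,7,9-trimethyl-1,4-dioxaspiro[4.5]decan-8-one (racemic; ketal at C2, free ketone at C5)
Conditions: HOCH2CH2OH (1.1 equiv), p-TsOH (cat.), toluene, reflux, Dean–Stark trap
Reagents that add atoms: ethylene glycol, OCCO
Why: Acid-catalysed ketalisation with azeotropic water removal should take only the C2 carbonyl, which lies between two CH2 groups, and spare the C5 carbonyl, which lies between a quaternary and a tertiary carbon; no stereocentre is set.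

Step 2
Reactants: 2 7,7,9-trimethyl-1,4-dioxaspiro[4.5]decan-8-one
Product: 4 allyl 7,7,9-trimethyl-1,4-dioxaspiro[4.5]dec-8-en-8-yl carbonate, via lithium enolate 3 (not isolated)
Conditions: LiN(SiMe3)2, THF, 0 °C; then ClCO2CH2CH=CH2, −78 °C
Reagents that add atoms: allyl chloroformate, C=CCOC(=O)Cl
Why: Enol carbonate formation: C10–H is the only enolisable position of 2, and the fully substituted, hindered lithium enolate should react with the hard chloroformate at oxygen.

Step 3
Reactants: 4 allyl enol carbonate
Product: 5 (9R)-7,7,9-trimethyl-9-(prop-2-enyl)-1,4-dioxaspiro[4.5]decan-8-one (C10 quaternary, R)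
Conditions: Pd2(dba)3 (2.5 mol %), (S)-t-BuPHOX (6 mol %), THF, 25 °C
Reagents that add atoms: none
Why: Decarboxylative asymmetric allylic alkylation (Tsuji allylation): zerovalent palladium ionises the allyl carbonate, CO2 leaves and the enolate is allylated at C10 inside the chiral pocket of the (S)-configured phosphinooxazoline, which should give the R quaternary centre by analogy with the enol carbonate of 2,2,6-trimethylcyclohexanone, the same substrate without the remote ketal.

Step 4
Reactants: 5 allyl ketone
Product: 6 (9R)-7,7,9-trimethyl-9-(2-oxopropyl)-1,4-dioxaspiro[4.5]decan-8-one (1,4-diketone C5/C8)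
Conditions: PdCl2 (10 mol %), Cu(OAc)2·H2O (25 mol %), O2 (1 atm), DMA/H2O, 23 °C
Reagents that add atoms: water, O
Why: Tsuji–Wacker oxidation of the monosubstituted alkene should give the methyl ketone (Markovnikov attack of water on the palladium-bound alkene), and the acetate-buffered copper co-catalyst keeps the medium mild enough for the dioxolane.

Step 5
Reactants: 6 1,4-diketone
Product: 7 (7aR)-6,6-(ethylenedioxy)-4,4,7a-trimethyl-1,4,5,6,7,7a-hexahydro-2H-inden-2-one (cyclopentenone C8(=O)–C7H=C5 fused to ring A)
Conditions: KOH (powdered), xylenes, 110 °C, Dean–Stark trap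
Reagents that add atoms: none
Why: Intramolecular aldol condensation (5-enolexo-exo-trig attack of the methyl carbon C7 on the C5 carbonyl, then loss of water) is the only closure of this 1,4-diketone that gives an unstrained ring and is known to overcome the hindrance of such a C5 carbonyl when water is removed at high temperature.

Step 6
Reactants: 7 bicyclic enone
Product: 9 enone 7 carrying a 3-oxobutyl group at C9 trans to the C10 methyl, via lithium dienolate 8 (not isolated)
Conditions: LiN(i-Pr)2, THF, −78 °C; then CH2=CHCOCH3, −78 °C; then H2O
Reagents that add atoms: methyl vinyl ketone, C=CC(C)=O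
Why: Kinetic deprotonation followed by Michael addition: C9 carries the only acidic hydrogens of 7 (C4 and C10 are quaternary), and the flat cross-conjugated dienolate should add to the enone from the face opposite the C10 methyl, so that the side chain is first placed trans to it, an error that step 11 corrects.

Step 7
Reactants: 9 enone methyl ketone
Product: 10 enone bis-ketal (dioxolanes at C2 and C13, enone C8 free)
Conditions: (TMSOCH2)2, TMSOTf (5 mol %), CH2Cl2, −78 °C; pyridine quench
Reagents that add atoms: 1,2-bis(trimethylsilyloxy)ethane, C[Si](C)(C)OCCO[Si](C)(C)C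
Why: Ketalisation with the bis-silyl ether under TMSOTf catalysis at low temperature should pick the saturated methyl ketone and leave the less electrophilic, hindered cyclopentenone carbonyl free.

Step 8
Reactants: 10 enone bis-ketal
Product: 11 allylic alcohol (C8–OH cis to the C9 side chain, trans to the C10 methyl)
Conditions: i-Bu2AlH, CH2Cl2, −78 °C; then H2O
Reagents that add atoms: none
Why: 1,2-Reduction of the enone with an electrophilic aluminium hydride, hydride arriving anti to the neighbouring C9 side chain so that the hydroxyl comes to lie cis to it and trans to the C10 methyl; this centre is only a temporary directing group and is oxidised again in step 10.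

Step 9
Reactants: 11 allylic alcohol
Product: 12 cyclopropyl carbinol (cyclopropane C5–C6–C7, C6 on the face of the hydroxyl, trans to the C10 methyl)
Conditions: Et2Zn, CH2I2, CH2Cl2, 0 to 23 °C; then H2O
Reagents that add atoms: diiodomethane, ICI
Why: Hydroxyl-directed Simmons–Smith cyclopropanation (Et2Zn/CH2I2 variant): the zinc alkoxide should deliver CH2, the future C6, to the C5=C7 bond on its own face, which is also the face away from the C10 methyl, and the new centres C5 and C7 are given up again in step 11.

Step 10
Reactants: 12 cyclopropyl carbinol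
Product: 13 tricyclic cyclopropyl ketone (bicyclo[3.1.0]hexan-2-one C5–C6–C7/C8=O fused to ring A)
Conditions: DMP (1,1,1-triacetoxy-1,1-dihydro-1,2-benziodoxol-3(1H)-one), pyridine, CH2Cl2, 23 °C
Reagents that add atoms: none
Why: Oxidation of the secondary cyclopropyl carbinol with a hypervalent iodine reagent (Dess–Martin oxidation) under pyridine buffering avoids the acid that would open the cyclopropane or the ketals.

Step 11
Reactants: 13 tricyclic cyclopropyl ketone
Product: 18 trans-decalone (C8 ketone; 5-H trans to the C10 methyl; C9 side chain equatorial and cis to the C10 methyl; dioxolanes at C2 and C13), via O-stannyl ketyl radical 14 (not isolated), via ring-enlarged C5 radical 15 (not isolated), via tributyltin enolate 16 (not isolated), via 9-epi ketone 17 (not isolated)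
Conditions: Bu3SnH (1.5 equiv) and AIBN (0.2 equiv) in toluene, added over 8 h to 13 in toluene (0.005 M), reflux; then NaOMe (cat.), MeOH, 40 °C; then H2O
Reagents that add atoms: none
Why: Bu3Sn• adds to the C8 carbonyl oxygen to give ketyl 14, a cyclopropylcarbinyl radical whose β-scission is reversible: cleavage of the outer C6–C7 bond gives a primary radical on quaternary C5 that re-closes quickly, whereas cleavage of the shared C5–C7 bond turns the five-membered ring C5–C7–C8–C9–C10 into the six-membered ring B (C5–C6–C7–C8–C9–C10) and gives the tertiary radical 15, the thermodynamic sink, which takes H from Bu3SnH to give tin enolate 16. The closest known reactions are the Bu3SnH- or SmI2-induced fragmentations of bicyclo[n.1.0]alkan-2-ones, in which endocyclic cleavage with ring enlargement wins when it leads to the more substituted radical and the hydrogen donor is kept dilute, and the opening of the thujone C4 radical (a bicyclo[3.1.0]hexyl radical with a fully substituted distal bridgehead) to a six-membered p-menthenone radical. No ring is closed by bond formation: ring B arises by one-carbon enlargement through cleavage of the zero bridge of the bicyclo[3.1.0]hexanone. At C5 the planar radical is shielded on one face by the axial C10 methyl and the axial C4 methyl, so H should arrive on the opposite face and give the trans-decalin, the symmetric C2 ketal adding no bias towards a cis fusion; at C9, methanolysis of 16 gives 17 and methoxide equilibrates this centre alpha to the C8 ketone to the equatorial side chain, cis to the C10 methyl. The step needs endocyclic over exocyclic cleavage, which is secured by the tertiary versus primary radical, by the strain released from the cyclopropane-fused cyclopentanone and by slow addition of the stannane; the ketals are inert and no other reducible group is present.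

Step 12
Reactants: 18 trans-decalone
Product: 20 C7=C8 enol triflate, via lithium enolate 19 (not isolated)
Conditions: LiN(i-Pr)2, THF, −78 °C; then N-(5-chloropyridin-2-yl)bis(trifluoromethanesulfonimide), −78 °C; then H2O
Reagents that add atoms: N-(5-chloropyridin-2-yl)bis(trifluoromethanesulfonimide), O=S(=O)(N(c1ccc(Cl)cn1)S(=O)(=O)C(F)(F)F)C(F)(F)F
Why: Kinetic enolate formation and O-sulfonylation: the bulky amide should remove the unhindered C7–H and not the tertiary C9–H next to quaternary C10, so that the triflate fixes the place of the future C7=C8 double bond and C9 is not touched.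

Step 13
Reactants: 20 enol triflate
Product: 21 8-methyl-Δ7 decalin bis-ketal (ring B complete)
Conditions: MeMgBr, Fe(acac)3 (5 mol %), THF/NMP, −30 to 0 °C
Reagents that add atoms: methylmagnesium bromide, C[Mg]Br
Why: Iron-catalysed Kumada-type cross-coupling of the alkenyl triflate with MeMgBr should replace OTf by the C17 methyl with retention of the double bond position at a temperature at which the ketals are inert.

Step 14
Reactants: 21 bis-ketal
Product: 22 diketone (C2 ketone and C13 methyl ketone)
Conditions: 1 M HCl, THF, 23 °C
Reagents that add atoms: water, O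
Why: Acid-catalysed ketal hydrolysis frees both ketones, the C2 ketal being strained by its axial oxygen syn to the axial C4 and C10 methyls, under conditions too mild to protonate the trisubstituted C7=C8 alkene.

Step 15
Reactants: 22 diketone
Product: 23 ethyl (13E)-enoate (C2 ketone retained)
Conditions: (EtO)2P(O)CH2CO2Et, NaH, THF, 0 to 23 °C; then H2O
Reagents that add atoms: triethyl phosphonoacetate, CCOC(=O)CP(=O)(OCC)OCC
Why: Horner–Wadsworth–Emmons olefination: the stabilised phosphonate anion should choose the open-chain methyl ketone over the C2 ketone, where addition forces a group into the axial position syn to two axial methyls, and reversible addition should favour the E-enoate.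

Step 16
Reactants: 23 keto enoate
Product: 24 (2S,5R,9R,10R,13E)-labda-7,13-diene-2,15-diol
Conditions: i-Bu2AlH (excess), CH2Cl2, −78 °C; then H2O
Reagents that add atoms: none
Why: Hydride reduction: i-Bu2AlH should take the enoate to the allylic alcohol by double 1,2-addition and attack the C2 ketone from the face opposite the axial C4 and C10 methyls (equatorial attack), which sets the axial C2 alcohol with S configuration.

Step 17
Reactants: 24 diol
Product: 25 (2S,5R,9R,10R,13E)-labda-7,13-diene-2,15-diyl diacetate (target)
Conditions: Ac2O, pyridine, DMAP (cat.), CH2Cl2, 23 °C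
Reagents that add atoms: acetic anhydride, CC(=O)OC(C)=O
Why: DMAP-catalysed acylation should esterify both the primary allylic and the hindered axial secondary alcohol without change at any stereocentre.

Compound list
1 | 2,2,6-trimethylcyclohexane-1,4-dione (racemic) | CC1CC(=O)CC(C)(C)C1=O | starting material
2 | 7,7,9-trimethyl-1,4-dioxaspiro[4.5]decan-8-one (racemic) | CC1CC2(OCCO2)CC(C)(C)C1=O | intermediate
3 | lithium enolate of 2 | [Li]OC1=C(C)CC2(OCCO2)CC1(C)C | intermediate
4 | allyl 7,7,9-trimethyl-1,4-dioxaspiro[4.5]dec-8-en-8-yl carbonate | C=CCOC(=O)OC1=C(C)CC2(OCCO2)CC1(C)C | intermediate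
5 | (9R)-7,7,9-trimethyl-9-(prop-2-enyl)-1,4-dioxaspiro[4.5]decan-8-one | C=CC[C@]1(C)CC2(OCCO2)CC(C)(C)C1=O | intermediate
6 | (9R)-7,7,9-trimethyl-9-(2-oxopropyl)-1,4-dioxaspiro[4.5]decan-8-one | CC(=O)C[C@]1(C)CC2(OCCO2)CC(C)(C)C1=O | intermediate
7 | (7aR)-6,6-(ethylenedioxy)-4,4,7a-trimethyl-1,4,5,6,7,7a-hexahydro-2H-inden-2-one | O=C1C=C2C(C)(C)CC3(OCCO3)C[C@@]2(C)C1 | intermediate
8 | cross-conjugated lithium dienolate of 7 (C8–OLi, C8=C9, C5=C7) | [Li]OC1=C[C@]2(C)CC3(OCCO3)CC(C)(C)C2=C1 | intermediate
9 | enone 7 with a 3-oxobutyl group at C9, trans to the C10 methyl | CC(=O)CC[C@H]1C(=O)C=C2C(C)(C)CC3(OCCO3)C[C@@]12C | intermediate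
10 | enone bis-ketal (dioxolanes at C2 and C13) | CC1(CC[C@H]2C(=O)C=C3C(C)(C)CC4(OCCO4)C[C@@]23C)OCCO1 | intermediate
11 | allylic alcohol (C8–OH cis to the C9 chain) | CC1(CC[C@H]2[C@@H](O)C=C3C(C)(C)CC4(OCCO4)C[C@@]23C)OCCO1 | intermediate
12 | cyclopropyl carbinol (C6 syn to OH, trans to the C10 methyl) | CC1(CC[C@H]2[C@@H](O)[C@H]3C[C@]34C(C)(C)CC5(OCCO5)C[C@@]24C)OCCO1 | intermediate
13 | tricyclic cyclopropyl ketone | CC1(CC[C@H]2C(=O)[C@H]3C[C@]34C(C)(C)CC5(OCCO5)C[C@@]24C)OCCO1 | intermediate
14 | O-tributylstannyl ketyl radical at C8 | CC1(CC[C@H]2[C](O[Sn](CCCC)(CCCC)CCCC)[C@H]3C[C@]34C(C)(C)CC5(OCCO5)C[C@@]24C)OCCO1 | intermediate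
15 | ring-enlarged tertiary C5 radical (tin enolate C7=C8) | CC1(CC[C@H]2C(O[Sn](CCCC)(CCCC)CCCC)=CC[C]3C(C)(C)CC4(OCCO4)C[C@@]23C)OCCO1 | intermediate
16 | tributyltin enolate of the trans-decalone (9-epi) | CC1(CC[C@H]2C(O[Sn](CCCC)(CCCC)CCCC)=CC[C@@H]3C(C)(C)CC4(OCCO4)C[C@@]23C)OCCO1 | intermediate
17 | 9-epi trans-decalone (C9 chain axial) | CC1(CC[C@H]2C(=O)CC[C@@H]3C(C)(C)CC4(OCCO4)C[C@@]23C)OCCO1 | intermediate
18 | trans-decalone (C8 ketone, C9 chain equatorial) | CC1(CC[C@@H]2C(=O)CC[C@@H]3C(C)(C)CC4(OCCO4)C[C@@]23C)OCCO1 | intermediate
19 | kinetic lithium enolate of 18 (C7=C8) | CC1(CC[C@@H]2C(O[Li])=CC[C@@H]3C(C)(C)CC4(OCCO4)C[C@@]23C)OCCO1 | intermediate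
20 | C7=C8 enol triflate | CC1(CC[C@@H]2C(OS(=O)(=O)C(F)(F)F)=CC[C@@H]3C(C)(C)CC4(OCCO4)C[C@@]23C)OCCO1 | intermediate
21 | 8-methyl-Δ7 decalin bis-ketal | CC1(CC[C@@H]2C(C)=CC[C@@H]3C(C)(C)CC4(OCCO4)C[C@@]23C)OCCO1 | intermediate
22 | diketone (C2 and C13) | CC(=O)CC[C@@H]1C(C)=CC[C@@H]2C(C)(C)CC(=O)C[C@@]12C | intermediate
23 | ethyl (13E)-enoate with C2 ketone | CCOC(=O)/C=C(\C)CC[C@@H]1C(C)=CC[C@@H]2C(C)(C)CC(=O)C[C@@]12C | intermediate
24 | (2S,5R,9R,10R,13E)-labda-7,13-diene-2,15-diol | OC/C=C(\C)CC[C@@H]1C(C)=CC[C@@H]2C(C)(C)C[C@H](O)C[C@@]12C | intermediate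
25 | (2S,5R,9R,10R,13E)-labda-7,13-diene-2,15-diyl diacetate | CC(=O)OC/C=C(\C)CC[C@@H]1C(C)=CC[C@@H]2C(C)(C)C[C@H](OC(C)=O)C[C@@]12C | target

Total step count: 17. Longest linear sequence: 17 (the route is linear from 1).

Steps most likely to fail

Step 11.
- Risk: hydrogen may be transferred to the primary radical from the kinetically preferred cleavage of the outer C6–C7 bond before it re-closes, so that no ring enlargement takes place. Hydrogen may also be delivered to the wrong face of C5.
- Fallback: cationic instead of radical opening, setting out from 13 and coming back at 20. Heating 13 with p-TsOH·H2O in wet acetone should protonate the C8 carbonyl and break the same C5–C7 bond heterolytically, because only this cleavage gives a tertiary cation.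
- Loss of a C6 proton and conjugation follow, and both ketals are hydrolysed. Acid equilibration through the enol and dienol sets C9 and C5 and should give the trans-fused enetrione F1.
- The two saturated ketones are ketalised again with (TMSOCH2)2 and TMSOTf to give the enone bis-ketal F2. Conjugate reduction with LiBH(s-Bu)3, followed by the triflimide of step 12, traps the C7=C8 enolate as 20.

Step 9.
- Risk: methylene transfer to the trisubstituted alkene between two quaternary carbons may be sluggish, and the zinc salts may ionise the allylic alcohol.
- Fallback: no cyclopropane, a 1,2-vinyl shift enlarges the ring instead, setting out from 10 and coming back at 18. LiCHBr2, made from CH2Br2 and lithium 2,2,6,6-tetramethylpiperidide at −90 °C, adds to the enone carbonyl to give the dibromomethyl carbinol F3.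
- n-BuLi (2 equiv, −78 °C) generates the β-oxido carbenoid. The vinyl carbon migrates to the carbenoid carbon (which becomes C7, the former enone CH becoming C6), and protonation of the dienolate gives the ring-enlarged β,γ-enone F4.
- Hydrogen-atom-transfer hydrogenation (Mn(dpm)3, PhSiH3, t-BuOOH, i-PrOH) places H on C6 and then on the tertiary C5 radical from the face opposite the axial methyls. This gives 17, which NaOMe in MeOH equilibrates to 18.

Step 15.
- Risk: E/Z control at the methyl ketone may be poor, and olefination may compete at the C2 ketone.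
- Fallback: alkyne carboalumination in place of carbonyl olefination, setting out from 22 and coming back at 24. LiN(i-Pr)2 (1 equiv) removes a proton from the accessible C16 methyl and ClP(O)(OEt)2 traps the enolate. More LiN(i-Pr)2 eliminates the enol phosphate to give the terminal alkyne ketone F5.
- NaBH4 in MeOH attacks the C2 ketone from the face opposite the axial methyls and gives the axial alkynol F6.
- Syn-carboalumination with AlMe3 and Cp2ZrCl2 (cat.), then n-BuLi and paraformaldehyde, places the methyl on C13 and CH2OH on C14 with the E geometry fixed by the syn addition. This gives 24.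

Further compounds
F1 | step 11 | trans-fused enetrione (C8 enone Δ6, ketones at C2 and C13) | CC(=O)CC[C@@H]1C(=O)C=C[C@@H]2C(C)(C)CC(=O)C[C@@]12C
F2 | step 11 | enone bis-ketal (C8 enone Δ6, dioxolanes at C2 and C13) | CC1(CC[C@@H]2C(=O)C=C[C@@H]3C(C)(C)CC4(OCCO4)C[C@@]23C)OCCO1
F3 | step 9 | dibromomethyl carbinol of enone 10 | CC1(CC[C@H]2[C@](O)(C(Br)Br)C=C3C(C)(C)CC4(OCCO4)C[C@@]23C)OCCO1
F4 | step 9 | ring-enlarged β,γ-enone (C8 ketone, C5=C6) | CC1(CC[C@H]2C(=O)CC=C3C(C)(C)CC4(OCCO4)C[C@@]23C)OCCO1
F5 | step 15 | terminal alkyne ketone (C13≡CH, C2 ketone) | C#CCC[C@@H]1C(C)=CC[C@@H]2C(C)(C)CC(=O)C[C@@]12C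
F6 | step 15 | axial alkynol (C13≡CH, 2S alcohol) | C#CCC[C@@H]1C(C)=CC[C@@H]2C(C)(C)C[C@H](O)C[C@@]12C
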